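Ring A (C4a, C5, C6, C7, C8, C8a) carries oxygen on the alternate carbons C5, C7 and C8a and the carbonyl carbon C4 on C4a, the signature of a folded polyketide chain. The route therefore rests on the C4a–C8a disconnection: a magnesium-templated Claisen cyclisation turns an open-chain 3,5,7-triketo ester, whose central methine already bears the silyl-protected C6 side chain and whose terminus bears the C3 oxygen as a benzyl ether, into the fully substituted acylphloroglucinol in one operation. Aroylation of the two less hindered hydroxyls, benzylation of the hindered one, Baker–Venkataraman transfer and closure of ring C through the C8a oxygen then lead to the 6-alkyl flavonol.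

Key step: step 6

Remark: ring A oxygens of the intermediates are named by the flavone position they end up at (O1 on C8a, O5, O7). Compounds 7, 9 and 14 each hold one freely enolising methine and are racemic; the target has no stereocentre.

Step 1
Reactants: 1 3-methylbutane-1,3-diol
Product: 2 4-iodo-2-methylbutan-2-ol
Conditions: I2, PPh3, imidazole, CH2Cl2, 0 °C to rt
Reagents that add atoms: iodine, II
Why: Appel-type iodination should convert only the primary hydroxyl, because the tertiary alcohol forms its alkoxyphosphonium salt slowly and cannot be displaced by iodide in an SN2 reaction.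

Step 2
Reactants: 2 4-iodo-2-methylbutan-2-ol
Product: 3 triethyl[(4-iodo-2-methylbutan-2-yl)oxy]silane
Conditions: Et3SiOTf, 2,6-lutidine, CH2Cl2, −78 to 0 °C
Reagents that add atoms: triethylsilyl trifluoromethanesulfonate, CC[Si](CC)(CC)OS(=O)(=O)C(F)(F)F
Why: Silylation with a silyl triflate and a hindered pyridine base is the standard way to cap a tertiary alcohol and should leave the primary iodide untouched.

Step 3
Reactants: 3 triethyl[(4-iodo-2-methylbutan-2-yl)oxy]silane; 4 acetylacetone
Product: 5 3-[3-methyl-3-(triethylsilyloxy)butyl]pentane-2,4-dione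
Conditions: K2CO3, acetone, reflux (4 in twofold excess)
Reagents that add atoms: none
Why: The potassium enolate of acetylacetone, kept in excess to suppress dialkylation, should displace the unhindered primary iodide at carbon in a classical SN2 C-alkylation of a 1,3-diketone, and the silyl ether is inert to carbonate.

Step 4
Reactants: 5 3-[3-methyl-3-(triethylsilyloxy)butyl]pentane-2,4-dione; 6 dimethyl carbonate
Product: 7 methyl 4-[3-methyl-3-(triethylsilyloxy)butyl]-3,5-dioxohexanoate
Conditions: LiN(iPr)2 (3.0 equiv), THF, −78 to 0 °C; then 6, 0 °C; AcOH quench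
Reagents that add atoms: none
Why: Two equivalents of amide base generate the 1,3-dianion, whose terminal methyl carbanion is the most nucleophilic site and should be acylated by dimethyl carbonate in a Claisen-type carbomethoxylation, the third equivalent absorbing the more acidic diketo ester as it forms.

Step 5
Reactants: 7 methyl 4-[3-methyl-3-(triethylsilyloxy)butyl]-3,5-dioxohexanoate; 8 2-(benzyloxy)-N-methoxy-N-methylacetamide
Product: 9 methyl 8-(benzyloxy)-4-[3-methyl-3-(triethylsilyloxy)butyl]-3,5,7-trioxooctanoate
Conditions: LiN(iPr)2 (3.3 equiv), THF, −78 to 0 °C; then 8, −78 to −20 °C; AcOH, −78 °C; product used without storage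
Reagents that add atoms: none
Why: The 2,4,6-trianion reacts at its last-formed and least stabilised carbanion, the C6 methyl, and acylation by the N-methoxy-N-methylamide (polyanion Claisen acylation) should stop at the chelated tetrahedral adduct, so the still more acidic triketo ester is released only on the cold acidic quench.

Step 6
Reactants: 9 methyl 8-(benzyloxy)-4-[3-methyl-3-(triethylsilyloxy)butyl]-3,5,7-trioxooctanoate
Product: 10 2-(benzyloxy)-1-{2,4,6-trihydroxy-3-[3-methyl-3-(triethylsilyloxy)butyl]phenyl}ethanone
Conditions: Mg(OMe)2 (5 equiv), MeOH, rt then 50 °C, Ar; cold 0.5 M HCl to pH 4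
Reagents that add atoms: none
Why: Mg(OMe)2 removes the most acidic protons first, those of the C6 methylene of the chain (future C4a) and of the C4 methine, and holds both β-diketone units as magnesium chelates, so the ketone carbonyls are tied up as enolates while the ester, whose α-methylene is the least acidic site, remains a free electrophile. The chelated C4a carbanion then attacks the ester carbon (future C8a) in a Claisen condensation, methoxide leaves, and the cyclohexane-1,3,5-trione enolises irreversibly to the phloroglucinol. The closest known reaction is the biomimetic Claisen cyclisation of 3,5,7-triketo esters and of the pyrones derived from them to acylphloroglucinols under magnesium alkoxide or hydroxide bases, the laboratory counterpart of the chalcone synthase closure. Ring A closes in a 6-exo-trig mode. No stereocentre is formed, and the labile methine of 9 becomes the sp2 carbon C6. The step needs chemoselectivity for C-acylation over aldol closure of the ester α-carbon onto the C7 ketone of the chain and over pyrone formation, which is secured by chelation of the ketones, by the reversibility of lactone formation in methoxide, and by the silyl ether, which keeps the side-chain hydroxyl from forming a cyclic ketal.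

Step 7
Reactants: 10 2-(benzyloxy)-1-{2,4,6-trihydroxy-3-[3-methyl-3-(triethylsilyloxy)butyl]phenyl}ethanone; 11 4-(benzyloxy)benzoyl chloride
Product: 12 4-[(benzyloxy)acetyl]-5-hydroxy-6-[3-methyl-3-(triethylsilyloxy)butyl]-1,3-phenylene bis[4-(benzyloxy)benzoate]
Conditions: 11 (2.05 equiv), Et3N (2.3 equiv), CH2Cl2, −20 to 0 °C
Reagents that add atoms: none
Why: O-Acylation under amine base should take the unchelated para hydroxyl (future O7) first and then the ortho hydroxyl flanked by hydrogen (future O1), leaving the hydroxyl that is both chelated to the ketone and buttressed by the side chain (future O5), the order that bis-protection of 3-alkyl phloroacetophenones follows.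

Step 8
Reactants: 12 4-[(benzyloxy)acetyl]-5-hydroxy-6-[3-methyl-3-(triethylsilyloxy)butyl]-1,3-phenylene bis[4-(benzyloxy)benzoate]
Product: 13 4-[(benzyloxy)acetyl]-5-(benzyloxy)-6-[3-methyl-3-(triethylsilyloxy)butyl]-1,3-phenylene bis[4-(benzyloxy)benzoate]
Conditions: BnBr, K2CO3, Bu4NI (cat.), DMF, rt
Reagents that add atoms: benzyl bromide, BrCc1ccccc1
Why: Williamson benzylation of the remaining phenol with carbonate at room temperature should cap the future O5, the base being too weak at this temperature to enolise the ketone and start acyl transfer.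

Step 9
Reactants: 13 4-[(benzyloxy)acetyl]-5-(benzyloxy)-6-[3-methyl-3-(triethylsilyloxy)butyl]-1,3-phenylene bis[4-(benzyloxy)benzoate]
Product: 14 3-(benzyloxy)-4-{2-(benzyloxy)-3-[4-(benzyloxy)phenyl]-3-oxopropanoyl}-5-hydroxy-2-[3-methyl-3-(triethylsilyloxy)butyl]phenyl 4-(benzyloxy)benzoate
Conditions: LiN(SiMe3)2 (2.5 equiv), THF, −20 °C to rt; AcOH quench
Reagents that add atoms: none
Why: In this Baker–Venkataraman rearrangement the lithium enolate of the α-benzyloxy ketone should attack the only ortho ester through a six-membered transition state and the adduct should collapse to the 1,3-diketone phenoxide, the para ester being out of reach.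

Step 10
Reactants: 14 3-(benzyloxy)-4-{2-(benzyloxy)-3-[4-(benzyloxy)phenyl]-3-oxopropanoyl}-5-hydroxy-2-[3-methyl-3-(triethylsilyloxy)butyl]phenyl 4-(benzyloxy)benzoate
Product: 16 3,5-bis(benzyloxy)-2-[4-(benzyloxy)phenyl]-7-hydroxy-6-(3-hydroxy-3-methylbutyl)-4H-chromen-4-one, via 7-O-aroyl flavone 15 (not isolated)
Conditions: TsOH·H2O (0.3 equiv), MeOH–THF 2:1, 55 °C; then K2CO3 (4 equiv), rt
Reagents that add atoms: none
Why: Acid-catalysed cyclodehydration of the o-hydroxyaryl 1,3-diketone can use only the single free phenol, the C8a oxygen, so ring C should close with the side chain at C6 while the same methanolic acid removes the triethylsilyl ether, and the carbonate methanolysis that follows should cleave the aryl ester at O7 without harming the chromone or the tertiary alcohol, which has no free phenol beside it during the acid stage.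

Step 11
Reactants: 16 3,5-bis(benzyloxy)-2-[4-(benzyloxy)phenyl]-7-hydroxy-6-(3-hydroxy-3-methylbutyl)-4H-chromen-4-one
Product: 17 3,5,7-trihydroxy-2-(4-hydroxyphenyl)-6-(3-hydroxy-3-methylbutyl)-4H-chromen-4-one
Conditions: H2 (1 atm), Pd/C (10 wt %), EtOAc–MeOH, rt
Reagents that add atoms: none
Why: Catalytic hydrogenolysis should cleave the three benzyl ethers at O3, O5 and O4' and leave the chromone C2–C3 double bond and the tertiary alcohol untouched, as is routine for benzyl-protected flavonols.

Compound list
1 | 3-methylbutane-1,3-diol | CC(C)(O)CCO | starting material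
2 | 4-iodo-2-methylbutan-2-ol | CC(C)(O)CCI | intermediate
3 | triethyl[(4-iodo-2-methylbutan-2-yl)oxy]silane | CC[Si](CC)(CC)OC(C)(C)CCI | intermediate
4 | acetylacetone (pentane-2,4-dione) | CC(=O)CC(C)=O | starting material
5 | 3-[3-methyl-3-(triethylsilyloxy)butyl]pentane-2,4-dione | CC(=O)C(CCC(C)(C)O[Si](CC)(CC)CC)C(C)=O | intermediate
6 | dimethyl carbonate | COC(=O)OC | starting material
7 | methyl 4-[3-methyl-3-(triethylsilyloxy)butyl]-3,5-dioxohexanoate (racemic, enolising C4) | COC(=O)CC(=O)C(CCC(C)(C)O[Si](CC)(CC)CC)C(C)=O | intermediate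
8 | 2-(benzyloxy)-N-methoxy-N-methylacetamide | CON(C)C(=O)COCc1ccccc1 | starting material
9 | methyl 8-(benzyloxy)-4-[3-methyl-3-(triethylsilyloxy)butyl]-3,5,7-trioxooctanoate (racemic, enolising C4) | COC(=O)CC(=O)C(CCC(C)(C)O[Si](CC)(CC)CC)C(=O)CC(=O)COCc1ccccc1 | intermediate
10 | 2-(benzyloxy)-1-{2,4,6-trihydroxy-3-[3-methyl-3-(triethylsilyloxy)butyl]phenyl}ethanone | O=C(COCc1ccccc1)c1c(O)cc(O)c(CCC(C)(C)O[Si](CC)(CC)CC)c1O | intermediate
11 | 4-(benzyloxy)benzoyl chloride | O=C(Cl)c1ccc(OCc2ccccc2)cc1 | starting material
12 | 4-[(benzyloxy)acetyl]-5-hydroxy-6-[3-methyl-3-(triethylsilyloxy)butyl]-1,3-phenylene bis[4-(benzyloxy)benzoate] (10 aroylated on the future O7 and O1, future O5 free) | O=C(COCc1ccccc1)c1c(O)c(CCC(C)(C)O[Si](CC)(CC)CC)c(OC(=O)c2ccc(OCc3ccccc3)cc2)cc1OC(=O)c1ccc(OCc2ccccc2)cc1 | intermediate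
13 | 4-[(benzyloxy)acetyl]-5-(benzyloxy)-6-[3-methyl-3-(triethylsilyloxy)butyl]-1,3-phenylene bis[4-(benzyloxy)benzoate] | O=C(COCc1ccccc1)c1c(OCc2ccccc2)c(CCC(C)(C)O[Si](CC)(CC)CC)c(OC(=O)c2ccc(OCc3ccccc3)cc2)cc1OC(=O)c1ccc(OCc2ccccc2)cc1 | intermediate
14 | 3-(benzyloxy)-4-{2-(benzyloxy)-3-[4-(benzyloxy)phenyl]-3-oxopropanoyl}-5-hydroxy-2-[3-methyl-3-(triethylsilyloxy)butyl]phenyl 4-(benzyloxy)benzoate (racemic, enolising diketone methine) | O=C(c1ccc(OCc2ccccc2)cc1)C(OCc1ccccc1)C(=O)c1c(O)cc(OC(=O)c2ccc(OCc3ccccc3)cc2)c(CCC(C)(C)O[Si](CC)(CC)CC)c1OCc1ccccc1 | intermediate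
15 | 3,5-bis(benzyloxy)-2-[4-(benzyloxy)phenyl]-6-(3-hydroxy-3-methylbutyl)-4-oxo-4H-chromen-7-yl 4-(benzyloxy)benzoate | O=c1c(OCc2ccccc2)c(-c2ccc(OCc3ccccc3)cc2)oc2cc(OC(=O)c3ccc(OCc4ccccc4)cc3)c(CCC(C)(C)O)c(OCc3ccccc3)c12 | intermediate
16 | 3,5-bis(benzyloxy)-2-[4-(benzyloxy)phenyl]-7-hydroxy-6-(3-hydroxy-3-methylbutyl)-4H-chromen-4-one | O=c1c(OCc2ccccc2)c(-c2ccc(OCc3ccccc3)cc2)oc2cc(O)c(CCC(C)(C)O)c(OCc3ccccc3)c12 | intermediate
17 | 3,5,7-trihydroxy-2-(4-hydroxyphenyl)-6-(3-hydroxy-3-methylbutyl)-4H-chromen-4-one (no stereocentre) | CC(C)(O)CCc1c(O)cc2oc(-c3ccc(O)cc3)c(O)c(=O)c2c1O | target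

Total step count: 11. Longest linear sequence: 11 steps (1 to 17); compounds 4, 6, 8 and 11 are bought.

Steps most likely to fail

Step 6. The polyanion may be diverted from C-acylation into aldol closure of the ester α-carbon onto the C7 ketone of the chain, may stall at the lactone stage, or may be cut by methoxide in a retro-Claisen cleavage. The fallback moves the side chain to the ester α-carbon, so that an aldol adduct would carry a quaternary carbon and could not aromatise, and the Claisen closure then forms the C4a–C5 bond instead. It sets out from iodide 3. Methyl acetoacetate is C-alkylated with 3 (NaH, THF–DMF) to methyl 2-[3-methyl-3-(triethylsilyloxy)butyl]-3-oxobutanoate F1. Its dianion (NaH, then n-BuLi, THF, 0 °C) is acylated at C4 with N-methoxy-N-methylacetamide to methyl 2-[3-methyl-3-(triethylsilyloxy)butyl]-3,5-dioxohexanoate F2. The trianion of F2 (LiN(iPr)2) is acylated at C6 with 8 to methyl 8-(benzyloxy)-2-[3-methyl-3-(triethylsilyloxy)butyl]-3,5,7-trioxooctanoate F3. Treatment of F3 with Mg(OMe)2 in MeOH should then give the same acylphloroglucinol, so the fallback returns to the route at 10.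

Step 5. Trianion formation may be incomplete, or the trianion may act as a base towards the α-protons of the amide instead of adding to it, so that starting material is returned. The fallback inverts the order of the two chain extensions, so that the enolisable electrophile meets the easier dianion and the trianion meets an electrophile without acidic protons. It sets out from 5. The dianion of 5 (LiN(iPr)2, 2.2 equiv) is acylated at a terminal methyl with 8 to 1-(benzyloxy)-5-[3-methyl-3-(triethylsilyloxy)butyl]heptane-2,4,6-trione F4. The trianion of F4 is formed by kinetic deprotonation at the C7 methyl rather than at the alkoxy-bearing carbon and is carbomethoxylated with dimethyl carbonate 6, which returns the route at 9.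

Step 7. Discrimination between the two ketone-chelated hydroxyls may be insufficient, so that acylation reaches the hindered hydroxyl or over-acylation occurs, and material leaks into the 8-alkyl series. The fallback moves the differentiation to a bulky, reversible silylation and then puts the aroyl groups on exhaustively. It sets out from 10. Silylation with tBuMe2SiCl (2.1 equiv, imidazole, DMF, 0 °C) should take the two less hindered phenols and give 2-(benzyloxy)-1-{4,6-bis[(tert-butyldimethylsilyl)oxy]-2-hydroxy-3-[3-methyl-3-(triethylsilyloxy)butyl]phenyl}ethanone F5; wrongly silylated material can be desilylated and recycled. Mitsunobu benzylation of the remaining phenol (BnOH, PPh3, diisopropyl azodicarboxylate, toluene) gives 2-(benzyloxy)-1-{2-(benzyloxy)-4,6-bis[(tert-butyldimethylsilyl)oxy]-3-[3-methyl-3-(triethylsilyloxy)butyl]phenyl}ethanone F6. K2CO3 in MeOH cleaves only the aryl silyl ethers and gives 2-(benzyloxy)-1-{2-(benzyloxy)-4,6-dihydroxy-3-[3-methyl-3-(triethylsilyloxy)butyl]phenyl}ethanone F7. Exhaustive acylation of F7 with 11 (Et3N, DMAP cat., CH2Cl2) returns the route at 13.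

Further compounds
F1 | step 6 | methyl 2-[3-methyl-3-(triethylsilyloxy)butyl]-3-oxobutanoate | COC(=O)C(CCC(C)(C)O[Si](CC)(CC)CC)C(C)=O
F2 | step 6 | methyl 2-[3-methyl-3-(triethylsilyloxy)butyl]-3,5-dioxohexanoate | COC(=O)C(CCC(C)(C)O[Si](CC)(CC)CC)C(=O)CC(C)=O
F3 | step 6 | methyl 8-(benzyloxy)-2-[3-methyl-3-(triethylsilyloxy)butyl]-3,5,7-trioxooctanoate | COC(=O)C(CCC(C)(C)O[Si](CC)(CC)CC)C(=O)CC(=O)CC(=O)COCc1ccccc1
F4 | step 5 | 1-(benzyloxy)-5-[3-methyl-3-(triethylsilyloxy)butyl]heptane-2,4,6-trione | CC(=O)C(CCC(C)(C)O[Si](CC)(CC)CC)C(=O)CC(=O)COCc1ccccc1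
F5 | step 7 | 2-(benzyloxy)-1-{4,6-bis[(tert-butyldimethylsilyl)oxy]-2-hydroxy-3-[3-methyl-3-(triethylsilyloxy)butyl]phenyl}ethanone | O=C(COCc1ccccc1)c1c(O)c(CCC(C)(C)O[Si](CC)(CC)CC)c(O[Si](C)(C)C(C)(C)C)cc1O[Si](C)(C)C(C)(C)C
F6 | step 7 | 2-(benzyloxy)-1-{2-(benzyloxy)-4,6-bis[(tert-butyldimethylsilyl)oxy]-3-[3-methyl-3-(triethylsilyloxy)butyl]phenyl}ethanone | O=C(COCc1ccccc1)c1c(OCc2ccccc2)c(CCC(C)(C)O[Si](CC)(CC)CC)c(O[Si](C)(C)C(C)(C)C)cc1O[Si](C)(C)C(C)(C)C
F7 | step 7 | 2-(benzyloxy)-1-{2-(benzyloxy)-4,6-dihydroxy-3-[3-methyl-3-(triethylsilyloxy)butyl]phenyl}ethanone | O=C(COCc1ccccc1)c1c(OCc2ccccc2)c(CCC(C)(C)O[Si](CC)(CC)CC)c(O)cc1O
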